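The target is numbered C1 (C=O flanked by both substituents), C2 (OMe), C3‑H, C4 (C=O), C5‑H, C6 (heptadecyl). The oxygens on C2 and C4 and the chain‑bearing C6 sit on alternate carbons of the six‑membered ring, which is the footprint of a stearoyl‑primed tetraketide (C18 + 3 × C2); only the C1 oxygen, para to the C4 oxygen, lies outside this pattern.
Cuts in retrosynthetic order: the C1 oxygen (back to a 3‑alkyl‑5‑methoxyphenol), a sacrificial carboxyl on C5 together with the O–CH3 bond, ring bond C5–C6 (aldol), chain bond C1–C6 (Claisen), chain bond C2–C3 (γ‑acylation).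
Forward: a dioxinone (C4, C5 and the carboxyl) is extended by acetyl and then by stearoyl to a linear masked tetraketide. A biomimetic aldol aromatisation closes the only carbocycle, and methylation, unmasking/decarboxylation and para‑oxidation finish the route.
Helpers: the dioxinone is a temporary ring that masks the carboxyl end, makes C5 the nucleophile and leaves exactly one free phenol for methylation. This ring and the carboxyl group are removed together in step 6.
Stereochemistry: the target has no stereocentre and no configurable double bond. The one transient carbinol centre is destroyed in the step that creates it.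

Key step: step 4

Remark: 6 and 8 are drawn as keto tautomers although they should be largely enolised; in 8 the side‑chain carbons are counted C1' (next to the ring) to C21'.

Step 1
Reactants: 1 stearoyl chloride (octadecanoyl chloride)
Product: 2 N‑methoxy‑N‑methyloctadecanamide
Conditions: MeNH(OMe)·HCl, Et3N, CH2Cl2, 0 °C to rt
Reagents that add atoms: N,O‑dimethylhydroxylamine hydrochloride, CNOC.Cl
Why: Nucleophilic acyl substitution of an acid chloride by the hydroxylamine freed with Et3N (Weinreb amide formation) is fast, and no other functional group is present.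

Step 2
Reactants: 3 2,2,6‑trimethyl‑4H‑1,3‑dioxin‑4‑one; 4 acetyl chloride
Product: 6 2,2‑dimethyl‑6‑(2‑oxopropyl)‑4H‑1,3‑dioxin‑4‑one, via lithium dienolate 5 (not isolated)
Conditions: LiN(SiMe3)2, THF, −78 °C; then 4 (0.5 equiv), −78 °C; 1 M HCl
Reagents that add atoms: LiN(SiMe3)2, [Li+].C[Si](C)(C)[N-][Si](C)(C)C (its lithium stands in intermediate 5 only; 6 keeps nothing from it)
Why: Kinetic γ‑deprotonation of the vinylogous ester gives dienolate 5, which is C‑acylated at its exocyclic γ‑carbon (vinylogous Claisen‑type acylation of a dioxinone dienolate, the standard entry to keto‑dioxinones), the excess of 5 absorbing the acidic proton of 6.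

Step 3
Reactants: 6 2,2‑dimethyl‑6‑(2‑oxopropyl)‑4H‑1,3‑dioxin‑4‑one; 2 N‑methoxy‑N‑methyloctadecanamide
Product: 8 2,2‑dimethyl‑6‑(2,4‑dioxohenicosyl)‑4H‑1,3‑dioxin‑4‑one, via dilithium dianion 7 (not isolated)
Conditions: LiN(iPr)2 (2.2 equiv), THF, −78 to −40 °C; then 2, −40 to −20 °C; 1 M HCl to pH 3
Reagents that add atoms: LiN(iPr)2, [Li+].CC(C)[N-]C(C)C (its lithium stands in intermediate 7 only; 8 keeps nothing from it)
Why: Double deprotonation gives dianion 7, which reacts at its last‑formed and most basic terminal carbon (crossed Claisen condensation of a 1,3‑dicarbonyl dianion), and the Weinreb amide transfers the stearoyl group once only, so the full C24 tetraketide chain should result with its carboxyl end masked.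

Step 4
Reactants: 8 2,2‑dimethyl‑6‑(2,4‑dioxohenicosyl)‑4H‑1,3‑dioxin‑4‑one
Product: 10 5‑heptadecyl‑7‑hydroxy‑2,2‑dimethyl‑4H‑1,3‑benzodioxin‑4‑one, via aldol carbinol 9 (not isolated)
Conditions: Et3N, CH2Cl2, rt
Reagents that add atoms: none
Why: Et3N removes the doubly activated C1' proton of 8, the charge of the resulting extended dienolate reaches dioxinone C5, and C5 adds to the C4' (stearoyl) ketone to give carbinol 9, which loses water by E1cB elimination and enolises at C2' to the benzene ring of 10, an irreversible sink. The closest known reaction type is the biomimetic aldol aromatisation of diketo‑dioxinones and of 3,5,7‑triketo esters to resorcylates, the laboratory copy of the C2‑to‑C7 aldol folding of a stearoyl‑primed tetraketide by alkylresorcinol‑forming polyketide synthases. The single new ring, the carbocycle, closes through bond C4a–C5 of 10 (C5–C6 of the quinone) in a favoured 6‑(enolexo)‑exo‑trig mode. The carbinol carbon of 9 arises racemic and is erased by the dehydration, so no stereocontrol is required. The step needs C‑aldol closure in preference to Claisen closure onto the carboxyl carbon, lactonisation to a 2‑pyranone and O‑cyclisation to a 4‑pyranone, and the dioxinone ring secures this because it masks the carboxyl as an acylal that releases no acylketene at room temperature and holds C5 cis to the side chain across C5=C6 within reach of C4', while the acid‑free medium withholds the catalyst that pyranone formation needs. Regioselectivity follows from acidity and ring size, since the chain CH2 next to C4' is far less acidic than C1' and C3', and attack from C1' could only give a four‑membered ring.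

Step 5
Reactants: 10 5‑heptadecyl‑7‑hydroxy‑2,2‑dimethyl‑4H‑1,3‑benzodioxin‑4‑one
Product: 11 5‑heptadecyl‑7‑methoxy‑2,2‑dimethyl‑4H‑1,3‑benzodioxin‑4‑one
Conditions: MeI, K2CO3, acetone, reflux
Reagents that add atoms: methyl iodide, CI
Why: Williamson ether synthesis on the only free phenol of 10; the other phenolic oxygen and the carboxyl group are tied up in the dioxinone ring, so a monomethylation that is statistical on a free 5‑alkylresorcinol becomes unambiguous.

Step 6
Reactants: 11 5‑heptadecyl‑7‑methoxy‑2,2‑dimethyl‑4H‑1,3‑benzodioxin‑4‑one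
Product: 13 3‑heptadecyl‑5‑methoxyphenol, via salicylic acid 12 (not isolated)
Conditions: 6 M aq. KOH, MeOH–THF, sealed tube, 110 °C; then 3 M HCl to pH 1, 80 °C
Reagents that add atoms: water (as aq. KOH), O (its oxygen enters the carboxyl group of intermediate 12 and leaves again with CO2; 13 keeps only hydrogen from it)
Why: Hydroxide opens the aryl acylal with loss of acetone (saponification) to acid 12, whose carboxyl carbon is ortho and para to two oxygen donors and squeezed between two ortho substituents, so ipso‑protonation and loss of CO2 (protodecarboxylation of a resorcylic acid, as in standard preparations of olivetol‑type phenols) should follow on heating.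

Step 7
Reactants: 13 3‑heptadecyl‑5‑methoxyphenol
Product: 14 2‑methoxy‑6‑heptadecyl‑1,4‑benzoquinone (2‑heptadecyl‑6‑methoxycyclohexa‑2,5‑diene‑1,4‑dione)
Conditions: (KSO3)2NO (2.5 equiv), aq. KH2PO4, Bu4NHSO4 (cat.), CH2Cl2–H2O, rt
Reagents that add atoms: potassium nitrosodisulfonate (Fremy's salt), [K+].[K+].[O]N(S(=O)(=O)[O-])S(=O)(=O)[O-]
Why: Teuber oxidation, in which one equivalent of the nitroxyl radical abstracts the phenolic hydrogen, a second couples at the free para carbon between OMe and the chain, and loss of imidodisulfonate gives the para‑quinone, as is known for the monomethyl ethers of orcinol and olivetol.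

Compound list
1 | stearoyl chloride | CCCCCCCCCCCCCCCCCC(=O)Cl | starting material
2 | N‑methoxy‑N‑methyloctadecanamide | CCCCCCCCCCCCCCCCCC(=O)N(C)OC | intermediate
3 | 2,2,6‑trimethyl‑4H‑1,3‑dioxin‑4‑one | CC1=CC(=O)OC(C)(C)O1 | starting material
4 | acetyl chloride | CC(=O)Cl | starting material
5 | lithium dienolate of 3 (formed in the flask) | [Li+].C=C1C=C([O-])OC(C)(C)O1 | intermediate
6 | 2,2‑dimethyl‑6‑(2‑oxopropyl)‑4H‑1,3‑dioxin‑4‑one | CC(=O)CC1=CC(=O)OC(C)(C)O1 | intermediate
7 | dilithium dianion of 6 (formed in the flask) | [Li+].[Li+].C=C([O-])C=C1C=C([O-])OC(C)(C)O1 | intermediate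
8 | 2,2‑dimethyl‑6‑(2,4‑dioxohenicosyl)‑4H‑1,3‑dioxin‑4‑one | CCCCCCCCCCCCCCCCCC(=O)CC(=O)CC1=CC(=O)OC(C)(C)O1 | intermediate
9 | 5‑heptadecyl‑5‑hydroxy‑2,2‑dimethyl‑5,6‑dihydro‑4H‑1,3‑benzodioxine‑4,7(8H)‑dione (racemic, formed in the flask) | CCCCCCCCCCCCCCCCCC1(O)CC(=O)CC2=C1C(=O)OC(C)(C)O2 | intermediate
10 | 5‑heptadecyl‑7‑hydroxy‑2,2‑dimethyl‑4H‑1,3‑benzodioxin‑4‑one | CCCCCCCCCCCCCCCCCc1cc(O)cc2OC(C)(C)OC(=O)c12 | intermediate
11 | 5‑heptadecyl‑7‑methoxy‑2,2‑dimethyl‑4H‑1,3‑benzodioxin‑4‑one | CCCCCCCCCCCCCCCCCc1cc(OC)cc2OC(C)(C)OC(=O)c12 | intermediate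
12 | 2‑heptadecyl‑6‑hydroxy‑4‑methoxybenzoic acid (formed in the flask) | CCCCCCCCCCCCCCCCCc1cc(OC)cc(O)c1C(=O)O | intermediate
13 | 3‑heptadecyl‑5‑methoxyphenol | CCCCCCCCCCCCCCCCCc1cc(O)cc(OC)c1 | intermediate
14 | 2‑methoxy‑6‑heptadecyl‑1,4‑benzoquinone | CCCCCCCCCCCCCCCCCC1=CC(=O)C=C(OC)C1=O | target

Total steps: 7. Longest linear sequence: 6 (steps 2–7, or steps 1 and 3–7).

Steps most likely to fail

Step 3 (crossed Claisen condensation). What may go wrong:
- proton transfer from the acylated chain to unreacted dianion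
- slow attack of the delocalised dianion on a waxy amide that dissolves poorly in cold THF
- premature cyclisation during work‑up

The fallback replaces the dianion by soft enolisation. It sets out from 3 and 1 and comes back at 8. Allyl hydrogen malonate is converted with (COCl)2 and catalytic DMF into allyl 3‑chloro‑3‑oxopropanoate F1, which acylates lithium dienolate 5 (from 3) to allyl 4‑(2,2‑dimethyl‑4‑oxo‑4H‑1,3‑dioxin‑6‑yl)‑3‑oxobutanoate F2. MgCl2 and pyridine in CH2Cl2 then C‑acylate F2 with stearoyl chloride 1 at the carbon between ester and ketone, giving allyl 2‑[(2,2‑dimethyl‑4‑oxo‑4H‑1,3‑dioxin‑6‑yl)acetyl]‑3‑oxoicosanoate F3. Catalytic Pd(PPh3)4 with morpholine in THF removes the allyl group, and 2‑[(2,2‑dimethyl‑4‑oxo‑4H‑1,3‑dioxin‑6‑yl)acetyl]‑3‑oxoicosanoic acid F4 should lose CO2 spontaneously to give 8.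

Step 7 (para‑oxidation). What may go wrong:
- slow and incomplete oxidation, because the waxy phenol is poorly served by an aqueous oxidant
- attack at an ortho position
- oxidative coupling of phenoxyl radicals

The fallback installs nitrogen first by an ionic para‑substitution. It sets out from 13 and comes back at 14. Nitrosation (NaNO2, aq. HCl, EtOH–THF, 0 °C), which is para‑selective even between two flanking groups as with 3,5‑xylenol, should give 3‑heptadecyl‑5‑methoxy‑4‑nitrosophenol F9. Reduction with Na2S2O4 (aq. NaOH–EtOH) gives 4‑amino‑3‑heptadecyl‑5‑methoxyphenol F10. FeCl3 in aq. HCl–THF oxidises this to 4‑imino‑3‑heptadecyl‑5‑methoxycyclohexa‑2,5‑dien‑1‑one F11, which hydrolyses in the same medium to 14.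

Step 4 (aldol aromatisation). What may go wrong:
- diversion of an enol oxygen into pyranone formation
- stalling at the carbinol stage without dehydration
- insufficient nucleophilicity of the dioxinone carbon towards a ketone shielded by the long chain

The fallback closes the ring from an open β‑keto ester carbanion instead of the dioxinone. It sets out from 8 and comes back at 12, and hence at 13. Heating 8 in toluene at 110 °C with MeOH causes retro‑[4+2] loss of acetone to the acylketene 3,5,7‑trioxotetracos‑1‑en‑1‑one F5, which is trapped as methyl 3,5,7‑trioxotetracosanoate F6. Cs2CO3 in MeOH and then methanolic HCl bring about aldol closure and dehydration to methyl 2‑heptadecyl‑4,6‑dihydroxybenzoate F7. One equivalent of MeI with K2CO3 in acetone methylates the non‑chelated 4‑OH to methyl 2‑heptadecyl‑6‑hydroxy‑4‑methoxybenzoate F8. The conditions of step 6 then saponify F8 to 12 and decarboxylate it to 13.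

Further compounds
F1 | step 3 | allyl 3‑chloro‑3‑oxopropanoate | C=CCOC(=O)CC(=O)Cl
F2 | step 3 | allyl 4‑(2,2‑dimethyl‑4‑oxo‑4H‑1,3‑dioxin‑6‑yl)‑3‑oxobutanoate | C=CCOC(=O)CC(=O)CC1=CC(=O)OC(C)(C)O1
F3 | step 3 | allyl 2‑[(2,2‑dimethyl‑4‑oxo‑4H‑1,3‑dioxin‑6‑yl)acetyl]‑3‑oxoicosanoate | CCCCCCCCCCCCCCCCCC(=O)C(C(=O)OCC=C)C(=O)CC1=CC(=O)OC(C)(C)O1
F4 | step 3 | 2‑[(2,2‑dimethyl‑4‑oxo‑4H‑1,3‑dioxin‑6‑yl)acetyl]‑3‑oxoicosanoic acid | CCCCCCCCCCCCCCCCCC(=O)C(C(=O)O)C(=O)CC1=CC(=O)OC(C)(C)O1
F5 | step 4 | 3,5,7‑trioxotetracos‑1‑en‑1‑one (acylketene) | CCCCCCCCCCCCCCCCCC(=O)CC(=O)CC(=O)C=C=O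
F6 | step 4 | methyl 3,5,7‑trioxotetracosanoate | CCCCCCCCCCCCCCCCCC(=O)CC(=O)CC(=O)CC(=O)OC
F7 | step 4 | methyl 2‑heptadecyl‑4,6‑dihydroxybenzoate | CCCCCCCCCCCCCCCCCc1cc(O)cc(O)c1C(=O)OC
F8 | step 4 | methyl 2‑heptadecyl‑6‑hydroxy‑4‑methoxybenzoate | CCCCCCCCCCCCCCCCCc1cc(OC)cc(O)c1C(=O)OC
F9 | step 7 | 3‑heptadecyl‑5‑methoxy‑4‑nitrosophenol | CCCCCCCCCCCCCCCCCc1cc(O)cc(OC)c1N=O
F10 | step 7 | 4‑amino‑3‑heptadecyl‑5‑methoxyphenol | CCCCCCCCCCCCCCCCCc1cc(O)cc(OC)c1N
F11 | step 7 | 4‑imino‑3‑heptadecyl‑5‑methoxycyclohexa‑2,5‑dien‑1‑one | CCCCCCCCCCCCCCCCCC1=CC(=O)C=C(OC)C1=N
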